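**Strategy.** Everything rests on cutting ring C at C4–C4a and O1–C2. Ring A is a 4,5-dimethoxyresorcinol in which the oxygen that becomes O1 (on C8a) sits next to an unsubstituted, strongly nucleophilic carbon (the future C4a), and C2–C3–C4 with the 3-oxygen map onto an α-benzyloxy aroylacetate. Heating the two partners without acid should form the pyranone in one operation by C-acylation and cyclodehydration. The precursor is ethyl 2-benzyloxy-3-aryl-3-oxopropanoate 16, whose aryl group already carries the benzyl-protected 4'-oxygen and the (S)-4-benzyloxy-3-methylbutyl chain (stereocentre from the chiral pool). A single hydrogenolysis then frees all three hydroxyls.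

Key step: step 8

Remark 1: the (R)-hydroxy ester 4 gives the (3S) side chain without any inversion. Its ester carbon, not its CH2OH carbon, is carried into the chain, so only the CIP ranking changes.
Remark 2: ketoester 16 is made and used as a mixture of C2 epimers (and enol). That carbon becomes sp2 C3 of the chromone, so it is drawn without configuration.

**Route**

Step 1
Reactants: 1 3-hydroxy-4,5-dimethoxybenzaldehyde
Product: 3 4,5-dimethoxybenzene-1,3-diol, via aryl formate 2 (not isolated)
Conditions: mCPBA (1.1 equiv), CH2Cl2, 0 °C → rt; then MeOH, cat. HCl, rt; aq. NaHCO3 wash; stored under Ar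
Reagents that add atoms: 3-chloroperoxybenzoic acid (mCPBA), O=C(OO)c1cccc(Cl)c1
Why: Baeyer–Villiger (Dakin-type) oxidation, in which the aryl group activated by its para-methoxy group should migrate in preference to hydride, followed by acid-catalysed methanolysis of the labile formate so that the electron-rich diol never meets base and air together.

Step 2
Reactants: 4 methyl (R)-3-hydroxy-2-methylpropanoate
Product: 5 methyl (R)-3-(benzyloxy)-2-methylpropanoate
Conditions: BnOC(=NH)CCl3 (1.3 equiv), TfOH (5 mol %), CH2Cl2/cyclohexane, 0 °C → rt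
Reagents that add atoms: benzyl 2,2,2-trichloroacetimidate, N=C(OCc1ccccc1)C(Cl)(Cl)Cl
Why: acid-catalysed imidate O-benzylation avoids the base that would cause β-elimination or α-epimerisation of the β-hydroxy ester, so the chiral-pool stereocentre is kept.

Step 3
Reactants: 5 methyl (R)-3-(benzyloxy)-2-methylpropanoate
Product: 6 (R)-3-(benzyloxy)-2-methylpropanal
Conditions: DIBAL-H (1.1 equiv), CH2Cl2, −78 °C; MeOH quench at −78 °C, aq. potassium sodium tartrate; used crude at once
Reagents that add atoms: none
Why: partial ester reduction, in which the aluminium hemiacetal (held by chelation to the β-benzyloxy oxygen) should survive at −78 °C and release the aldehyde only on work-up, under non-basic conditions that leave the α-stereocentre alone.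

Step 4
Reactants: 6 (R)-3-(benzyloxy)-2-methylpropanal
Product: 7 (S)-{[(2-methylbut-3-en-1-yl)oxy]methyl}benzene [(S)-4-(benzyloxy)-3-methylbut-1-ene]
Conditions: Ph3PCH3Br (1.5 equiv), KHMDS (1.4 equiv), THF, 0 °C; then 6, −78 → 0 °C
Reagents that add atoms: methyltriphenylphosphonium bromide, C[P+](c1ccccc1)(c1ccccc1)c1ccccc1.[Br-]
Why: Wittig methylenation at low temperature with no excess base should trap the aldehyde faster than it enolises, so the centre is carried over unchanged (the S descriptor reflects only the new CIP ranking).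

Step 5
Reactants: 8 methyl 3-bromo-4-hydroxybenzoate
Product: 9 methyl 4-(benzyloxy)-3-bromobenzoate
Conditions: BnBr (1.1 equiv), K2CO3 (1.5 equiv), DMF, rt → 50 °C
Reagents that add atoms: benzyl bromide, BrCc1ccccc1
Why: Williamson ether synthesis on an acidic, ester-activated phenol.

Step 6
Reactants: 7 (S)-{[(2-methylbut-3-en-1-yl)oxy]methyl}benzene; 9 methyl 4-(benzyloxy)-3-bromobenzoate
Product: 12 4-(benzyloxy)-3-[(3S)-4-(benzyloxy)-3-methylbutyl]benzoic acid, via B-alkyl borane 10 (not isolated), via methyl ester 11 (not isolated)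
Conditions: 7 (1.3 equiv), 9-BBN-H (1.3 equiv), THF, 0 °C → rt; then 9 (1.0 equiv), PdCl2(dppf)·CH2Cl2 (5 mol %), aq. K3PO4 (3 equiv), DMF, 60 °C; then LiOH·H2O (5 equiv), MeOH/H2O, 60 °C; 1 M HCl to pH 2, acid–base extraction
Reagents that add atoms: lithium hydroxide, [Li+].[OH-]
Why: anti-Markovnikov hydroboration followed by B-alkyl Suzuki–Miyaura coupling (the bromide is activated by the para ester and dppf favours reductive elimination over β-hydride elimination), with saponification in the same aqueous basic pot and the stereocentre not involved.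

Step 7
Reactants: 12 4-(benzyloxy)-3-[(3S)-4-(benzyloxy)-3-methylbutyl]benzoic acid; 13 ethyl 2-(benzyloxy)acetate
Product: 16 ethyl 2-(benzyloxy)-3-{4-(benzyloxy)-3-[(3S)-4-(benzyloxy)-3-methylbutyl]phenyl}-3-oxopropanoate (C2 epimers), via acid chloride 14 (not isolated), via lithium enolate 15 (not isolated)
Conditions: 12, (COCl)2 (1.5 equiv), cat. DMF, CH2Cl2, 0 °C → rt, evaporate; separately 13 (2.3 equiv), LiHMDS (2.2 equiv), THF, −78 °C; add 14 in THF, −78 °C; AcOH quench
Reagents that add atoms: none
Why: Claisen-type C-acylation of a preformed ester enolate by an acid chloride, in which the second equivalent of enolate deprotonates the more acidic β-ketoester as it forms and so prevents double acylation.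

Step 8
Reactants: 3 4,5-dimethoxybenzene-1,3-diol; 16 ethyl 2-(benzyloxy)-3-{4-(benzyloxy)-3-[(3S)-4-(benzyloxy)-3-methylbutyl]phenyl}-3-oxopropanoate
Product: 19 3-(benzyloxy)-2-{4-(benzyloxy)-3-[(3S)-4-(benzyloxy)-3-methylbutyl]phenyl}-7-hydroxy-5,6-dimethoxy-4H-chromen-4-one, via acylketene 17 (not isolated), via C-acylated diketone 18 (not isolated)
Conditions: 3 (2 equiv), 16 (1 equiv), minimal Ph2O (or neat melt), Ar, 240–250 °C, EtOH and H2O distilled out as formed; no acid or base
Reagents that add atoms: none
Why: This is a Mentzer-type thermal condensation (the acid-free relative of the Simonis chromone synthesis): the enol of 16 loses ethanol to give α-oxoketene 17, which acylates the electron-rich ring of 3 at C6 (any O-acylation is reversible through the same ketene) and forms the C4–C4a bond in diketone 18. The hydroxyl on the neighbouring carbon then adds to the aryl ketone carbonyl in a 6-exo-trig closure, and loss of water forms O1–C2 and the aromatic pyranone. No stereocentre is created, the epimeric C2 of 16 becomes sp2 C3, and the remote (3S) centre is not touched. The step needs acylation at C6 and not at C2 of 3: C6 lies para to one hydroxyl and ortho to the other, the pattern resorcinols follow in such acylations, whereas C2 is wedged between two oxygens. It also needs chromone and not coumarin formation, which the absence of acid (no activation of the ketone for Pechmann-type ring attack) and the α-benzyloxy substituent should favour. After acylation at C6 only one hydroxyl is adjacent (the other neighbour is OMe), so closure has a single direction and the future 7-OH can stay free.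

Step 9
Reactants: 19 3-(benzyloxy)-2-{4-(benzyloxy)-3-[(3S)-4-(benzyloxy)-3-methylbutyl]phenyl}-7-hydroxy-5,6-dimethoxy-4H-chromen-4-one
Product: 20 3,7-dihydroxy-2-{4-hydroxy-3-[(3S)-4-hydroxy-3-methylbutyl]phenyl}-5,6-dimethoxy-4H-chromen-4-one
Conditions: H2 (1 atm), Pd(OH)2/C, THF/MeOH, rt
Reagents that add atoms: none
Why: catalytic hydrogenolysis should cleave the enol and aryl benzyl ethers quickly and the primary alkyl benzyl ether more slowly, while the fully substituted, cross-conjugated C2=C3 bond of the flavonol and the stereocentre stay intact.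

**Compound list**

1 | 3-hydroxy-4,5-dimethoxybenzaldehyde | COc1cc(C=O)cc(O)c1OC | starting material
2 | 3-hydroxy-4,5-dimethoxyphenyl formate | O=COc1cc(O)c(OC)c(OC)c1 | intermediate (not isolated)
3 | 4,5-dimethoxybenzene-1,3-diol | Oc1cc(O)c(OC)c(OC)c1 | intermediate
4 | methyl (R)-3-hydroxy-2-methylpropanoate | COC(=O)[C@H](C)CO | starting material
5 | methyl (R)-3-(benzyloxy)-2-methylpropanoate | COC(=O)[C@H](C)COCc1ccccc1 | intermediate
6 | (R)-3-(benzyloxy)-2-methylpropanal | O=C[C@H](C)COCc1ccccc1 | intermediate
7 | (S)-{[(2-methylbut-3-en-1-yl)oxy]methyl}benzene | C=C[C@H](C)COCc1ccccc1 | intermediate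
8 | methyl 3-bromo-4-hydroxybenzoate | COC(=O)c1ccc(O)c(Br)c1 | starting material
9 | methyl 4-(benzyloxy)-3-bromobenzoate | COC(=O)c1ccc(OCc2ccccc2)c(Br)c1 | intermediate
10 | 9-[(3S)-4-(benzyloxy)-3-methylbutyl]-9-borabicyclo[3.3.1]nonane | B1(CC[C@H](C)COCc2ccccc2)C2CCCC1CCC2 | intermediate (not isolated)
11 | methyl 4-(benzyloxy)-3-[(3S)-4-(benzyloxy)-3-methylbutyl]benzoate | COC(=O)c1ccc(OCc2ccccc2)c(CC[C@H](C)COCc2ccccc2)c1 | intermediate (not isolated)
12 | 4-(benzyloxy)-3-[(3S)-4-(benzyloxy)-3-methylbutyl]benzoic acid | OC(=O)c1ccc(OCc2ccccc2)c(CC[C@H](C)COCc2ccccc2)c1 | intermediate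
13 | ethyl 2-(benzyloxy)acetate | CCOC(=O)COCc1ccccc1 | starting material
14 | 4-(benzyloxy)-3-[(3S)-4-(benzyloxy)-3-methylbutyl]benzoyl chloride | ClC(=O)c1ccc(OCc2ccccc2)c(CC[C@H](C)COCc2ccccc2)c1 | intermediate (not isolated)
15 | lithium 2-(benzyloxy)-1-ethoxyethen-1-olate | [Li+].CCOC([O-])=COCc1ccccc1 | intermediate (not isolated)
16 | ethyl 2-(benzyloxy)-3-{4-(benzyloxy)-3-[(3S)-4-(benzyloxy)-3-methylbutyl]phenyl}-3-oxopropanoate (C2 epimers) | CCOC(=O)C(OCc1ccccc1)C(=O)c1ccc(OCc2ccccc2)c(CC[C@H](C)COCc2ccccc2)c1 | intermediate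
17 | 2-(benzyloxy)-3-{4-(benzyloxy)-3-[(3S)-4-(benzyloxy)-3-methylbutyl]phenyl}prop-1-ene-1,3-dione | O=C=C(OCc1ccccc1)C(=O)c1ccc(OCc2ccccc2)c(CC[C@H](C)COCc2ccccc2)c1 | intermediate (not isolated)
18 | 2-(benzyloxy)-1-{4-(benzyloxy)-3-[(3S)-4-(benzyloxy)-3-methylbutyl]phenyl}-3-(2,4-dihydroxy-5,6-dimethoxyphenyl)propane-1,3-dione | COc1c(O)cc(O)c(C(=O)C(OCc2ccccc2)C(=O)c2ccc(OCc3ccccc3)c(CC[C@H](C)COCc3ccccc3)c2)c1OC | intermediate (not isolated)
19 | 3-(benzyloxy)-2-{4-(benzyloxy)-3-[(3S)-4-(benzyloxy)-3-methylbutyl]phenyl}-7-hydroxy-5,6-dimethoxy-4H-chromen-4-one | COc1c(O)cc2oc(-c3ccc(OCc4ccccc4)c(CC[C@H](C)COCc4ccccc4)c3)c(OCc3ccccc3)c(=O)c2c1OC | intermediate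
20 | 3,7-dihydroxy-2-{4-hydroxy-3-[(3S)-4-hydroxy-3-methylbutyl]phenyl}-5,6-dimethoxy-4H-chromen-4-one | COc1c(O)cc2oc(-c3ccc(O)c(CC[C@H](C)CO)c3)c(O)c(=O)c2c1OC | target

**Step count**

Total: 9 steps. Longest linear sequence: 7 steps (steps 2, 3, 4, 6, 7, 8, 9, from 4 to 20).

**Steps most likely to fail**

1. Step 8. The ring of 3 may be acylated at the carbon between its two hydroxyls, which would lead to chelated 5-hydroxy isomers. An O-acylated intermediate may close through ring attack on the ketone to a coumarin. Benzyl groups may be lost or may migrate at 240 °C.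
Fallback: known chemistry that forms the same ring in a different bond order, setting out from 3 and acid chloride 14. Diol 3 would be treated with 2-(benzyloxy)acetonitrile, ZnCl2 and dry HCl in Et2O at 0 °C (Hoesch acylation) to precipitate 2-(benzyloxy)-1-(2,4-dihydroxy-5,6-dimethoxyphenyl)ethan-1-iminium chloride F1. Warm water should hydrolyse it to 2-(benzyloxy)-1-(2,4-dihydroxy-5,6-dimethoxyphenyl)ethan-1-one F2. The substitution pattern can be proved, and any isomer removed, at this cheap stage. The ketone F2 would be converted with LiHMDS (4.5 equiv, THF, −78 °C) into its trilithio derivative and C-aroylated with 14 (1 equiv), a Baker–Venkataraman-type acylation without O-protection. This rejoins the route at diketone 18, now isolated. AcOH with a trace of H2SO4 (or TsOH in toluene) at 80–100 °C should then close 18 to 19.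

2. Step 3. The reduction may run on to the primary alcohol or stop short, and the α-stereocentre of the aldehyde may erode during handling.
Fallback: setting out from 5, full reduction with LiAlH4 (THF, 0 °C) should give (S)-3-(benzyloxy)-2-methylpropan-1-ol F3. Swern oxidation ((COCl)2, DMSO, then i-Pr2NEt, −78 °C) would return to the route at 6, taken crude into step 4.

3. Step 1. The peracid may oxidise the free, electron-rich phenol ring, or hydride may migrate instead of aryl to give the benzoic acid.
Fallback: setting out from 1, the phenol would first be masked (BnBr, K2CO3, DMF) as 3-(benzyloxy)-4,5-dimethoxybenzaldehyde F4. mCPBA in CH2Cl2 should convert it into 3-(benzyloxy)-4,5-dimethoxyphenyl formate F5. K2CO3 in MeOH would cleave this to 3-(benzyloxy)-4,5-dimethoxyphenol F6. Hydrogenolysis (H2, Pd/C, EtOAc) would return to the route at 3.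

Further compounds
F1 | step 8 | 2-(benzyloxy)-1-(2,4-dihydroxy-5,6-dimethoxyphenyl)ethan-1-iminium chloride | COc1c(O)cc(O)c(C(=[NH2+])COCc2ccccc2)c1OC.[Cl-]
F2 | step 8 | 2-(benzyloxy)-1-(2,4-dihydroxy-5,6-dimethoxyphenyl)ethan-1-one | COc1c(O)cc(O)c(C(=O)COCc2ccccc2)c1OC
F3 | step 3 | (S)-3-(benzyloxy)-2-methylpropan-1-ol | OC[C@H](C)COCc1ccccc1
F4 | step 1 | 3-(benzyloxy)-4,5-dimethoxybenzaldehyde | COc1cc(C=O)cc(OCc2ccccc2)c1OC
F5 | step 1 | 3-(benzyloxy)-4,5-dimethoxyphenyl formate | O=COc1cc(OCc2ccccc2)c(OC)c(OC)c1
F6 | step 1 | 3-(benzyloxy)-4,5-dimethoxyphenol | Oc1cc(OCc2ccccc2)c(OC)c(OC)c1
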